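**Retrosynthetic overview**
1. Atom labels: C1 CH–O-methacrylate, C2 CH2, C3 CH–O-isobutyrate, C4 C(CH3), C5 CH beside ketone C6, C7 =CH, C8 =C(CH3), C9 CH, C10 CH, C11 C(CH3)2; rings: cyclobutane C4–C5–C10–C9, cyclohexenone C5–C6–C7–C8–C9–C10, cycloheptane C4–C3–C2–C1–C11–C10–C5.
2. The strategy rests on C4: a methyl-bearing quaternary cyclobutane carbon bonded to the carbinol C3 inside the seven-membered ring, so the C4 methyl and the C3–C4 bond both come from a C4 exocyclic methylene and a C3 aldehyde (hydrogen atom to the CH2, C4 to the carbonyl carbon); the two esters follow.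
3. The bicyclo[3.1.1]heptenone is closed at C7=C8 by intramolecular Horner–Wadsworth–Emmons reaction between a C5 ketophosphonate arm and a C9 acetyl arm on a 2-methylenecyclobutane.
4. The cyclobutane comes from dichloroketene [2+2] cycloaddition to the vinyl group of the chain alkene; a chiral lithium amide then distinguishes the two α-CH2 groups of the cyclobutanone so that the two different arms go on in order.
5. The chain C11–C1–C2–C3 with the C1 stereocentre comes from asymmetric reverse prenylation of 3-(PMBO)propanal; ring order: cyclobutane, cyclohexenone, cycloheptane.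

Key step: step 16

Abbreviations: TBS = tert-butyldimethylsilyl, TES = triethylsilyl, PMB = 4-methoxybenzyl, Ipc = isopinocampheyl; R = (3R)-3-(TBSO)-5-(PMBO)-2-methylpentan-2-yl (the C11–C1–C2–C3 chain).

Assumption: the (R,R)-amide of step 6 is taken to deprotonate the pro-C5 methylene, a sense inferred by analogy with other 3-substituted cyclobutanones and not certain (the mirror-image amide would be used if it proved opposite); lithium enolates and alkoxides that only pass through a step are not numbered.

**Route**

Step 1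
Reactants: 1 3-(PMBO)propan-1-ol
Product: 2 3-(PMBO)propanal
Conditions: PhI(OAc)2, TEMPO (10 mol %), CH2Cl2, rt
Reagents that add atoms: none
Why: TEMPO-catalysed oxoammonium oxidation of a primary alcohol stops at the aldehyde and leaves the PMB ether untouched.

Step 2
Reactants: 2 3-(PMBO)propanal; 3 3-methylbuta-1,2-diene
Product: 6 (3R)-1-(PMBO)-4,4-dimethylhex-5-en-3-ol, via prenylborane 4 (not isolated), via borinic ester 5 (not isolated)
Conditions: (−)-Ipc2BH [from (+)-α-pinene], 3, THF, −25 °C; then 2, −78 °C; NaOH, H2O2, 0 °C to rt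
Reagents that add atoms: none
Why: Brown allylboration in its reverse-prenylation form: hydroboration of the allene gives the γ,γ-dimethylallylborane, which adds through a closed six-membered chair transition state at its substituted terminus (creating the C11 quaternary carbon), and the Ipc groups from (+)-α-pinene direct the attack to the Si face of the aldehyde, which sets C1 as R.

Step 3
Reactants: 6 (3R)-1-(PMBO)-4,4-dimethylhex-5-en-3-ol
Product: 7 (3R)-3-(TBSO)-1-(PMBO)-4,4-dimethylhex-5-ene
Conditions: TBSOTf, 2,6-lutidine, CH2Cl2, −78 to 0 °C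
Reagents that add atoms: tert-butyldimethylsilyl trifluoromethanesulfonate, CC(C)(C)[Si](C)(C)OS(=O)(=O)C(F)(F)F
Why: Silyl triflate silylation is the standard protection of a hindered secondary alcohol next to a quaternary carbon.

Step 4
Reactants: 7 (3R)-3-(TBSO)-1-(PMBO)-4,4-dimethylhex-5-ene; 8 trichloroacetyl chloride
Product: 10 2,2-dichloro-3-R-cyclobutan-1-one (both ring epimers), via dichloroketene 9 (not isolated)
Conditions: Zn–Cu couple, Et2O/DME, slow addition of 8, rt
Reagents that add atoms: none
Why: Thermal [2+2] cycloaddition of dichloroketene to a monosubstituted alkene gives the 2,2-dichloro-3-alkylcyclobutanone regioselectively (carbonyl carbon to the CH2 terminus), DME ties up ZnCl2 so that the PMB and TBS ethers should survive, and the new ring stereocentre forms as both epimers, a difference that step 5 removes.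

Step 5
Reactants: 10 2,2-dichloro-3-R-cyclobutan-1-one
Product: 11 3-R-cyclobutan-1-one
Conditions: Zn dust, AcOH, rt
Reagents that add atoms: none
Why: Zinc reduction of an α,α-dichloroketone removes both chlorines and gives the cyclobutanone in which C10 is no longer a stereocentre.

Step 6
Reactants: 11 3-R-cyclobutan-1-one
Product: 12 (3S)-3-R-1-(triethylsilyloxy)cyclobut-1-ene (double bond C4=C5)
Conditions: (R,R)-bis(1-phenylethyl)amine, n-BuLi, TESCl (present from the start), THF, −100 °C
Reagents that add atoms: chlorotriethylsilane, CC[Si](Cl)(CC)CC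
Why: Group-selective deprotonation of a 3-substituted cyclobutanone by a C2-symmetric chiral lithium amide with in situ silyl chloride quench is a known desymmetrisation, and removal of a proton from the pro-C5 methylene fixes the configuration of C10 relative to the arm that follows (the C1 centre is too remote to interfere).

Step 7
Reactants: 12 (3S)-3-R-1-(triethylsilyloxy)cyclobut-1-ene; 13 diethyl (2-oxoethyl)phosphonate
Product: 14 (2S,3S)-2-[2-(diethoxyphosphoryl)-1-hydroxyethyl]-3-R-cyclobutan-1-one (arm on C5; both carbinol epimers)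
Conditions: BF3·OEt2, CH2Cl2, −78 °C; aq. NaHCO3
Reagents that add atoms: none
Why: Mukaiyama aldol addition under Lewis acid conditions uses no base, so the acidic phosphonoacetaldehyde is not deprotonated, and the aldehyde approaches the enol ether face away from the bulky C10 substituent, which sets C5 trans to it (the carbinol carbon is oxidised later).

Step 8
Reactants: 14 (2S,3S)-2-[2-(diethoxyphosphoryl)-1-hydroxyethyl]-3-R-cyclobutan-1-one
Product: 15 (2S,3S)-2-[2-(diethoxyphosphoryl)-1-(TESO)ethyl]-3-R-cyclobutan-1-one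
Conditions: TESCl, imidazole, DMF, 0 °C to rt
Reagents that add atoms: chlorotriethylsilane, CC[Si](Cl)(CC)CC
Why: Silylation blocks retro-aldol cleavage and elimination of the β-hydroxy ketone in the two basic steps that follow.

Step 9
Reactants: 15 (2S,3S)-2-[2-(diethoxyphosphoryl)-1-(TESO)ethyl]-3-R-cyclobutan-1-one; 16 acetaldehyde
Product: 17 (2S,3S,4R)-2-[2-(diethoxyphosphoryl)-1-(TESO)ethyl]-3-R-4-[1-(TESO)ethyl]cyclobutan-1-one
Conditions: LiN(iPr)2, THF, −78 °C; 16; then TESOTf, −78 to −40 °C
Reagents that add atoms: triethylsilyl trifluoromethanesulfonate, CC[Si](CC)(CC)OS(=O)(=O)C(F)(F)F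
Why: Kinetic deprotonation takes the only remaining α-CH2 (C9), the lithium enolate aldol addition to acetaldehyde occurs anti to the C10 substituent so that the C9 arm is trans to it and cis to the C5 arm, and the aldolate is silylated in the flask before it can revert (carbinol epimers again irrelevant).

Step 10
Reactants: 17 (2S,3S,4R)-2-[2-(diethoxyphosphoryl)-1-(TESO)ethyl]-3-R-4-[1-(TESO)ethyl]cyclobutan-1-one; 18 methyltriphenylphosphonium bromide
Product: 20 (2R,3S,4S)-2-[2-(diethoxyphosphoryl)-1-(TESO)ethyl]-1-methylidene-3-R-4-[1-(TESO)ethyl]cyclobutane, via methylenetriphenylphosphorane 19 (not isolated)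
Conditions: KN(SiMe3)2, THF, 0 °C; then 17, 0 °C to rt
Reagents that add atoms: none
Why: Wittig methylenation is fast on the strained cyclobutanone carbonyl, and the unstabilised ylide at low temperature limits enolisation of the flanking α-centres, whose all-trans arrangement is in any case the stable one.

Step 11
Reactants: 20 (2R,3S,4S)-2-[2-(diethoxyphosphoryl)-1-(TESO)ethyl]-1-methylidene-3-R-4-[1-(TESO)ethyl]cyclobutane
Product: 21 (2R,3S,4S)-2-[2-(diethoxyphosphoryl)-1-hydroxyethyl]-4-(1-hydroxyethyl)-1-methylidene-3-R-cyclobutane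
Conditions: PPTS, MeOH, rt
Reagents that add atoms: none
Why: Acid-catalysed methanolysis removes the two secondary TES ethers selectively, because the TBS ether at C1 is more hindered and far less labile and the PMB ether is inert.

Step 12
Reactants: 21 (2R,3S,4S)-2-[2-(diethoxyphosphoryl)-1-hydroxyethyl]-4-(1-hydroxyethyl)-1-methylidene-3-R-cyclobutane
Product: 22 (2R,3S,4S)-4-acetyl-2-[(diethoxyphosphoryl)acetyl]-1-methylidene-3-R-cyclobutane
Conditions: Dess–Martin periodinane, NaHCO3, CH2Cl2, 0 °C to rt
Reagents that add atoms: none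
Why: Dess–Martin oxidation turns both secondary alcohols into ketones under buffered, non-basic conditions, giving the C9 acetyl group and the C5 β-ketophosphonate without moving the exocyclic double bond.

Step 13
Reactants: 22 (2R,3S,4S)-4-acetyl-2-[(diethoxyphosphoryl)acetyl]-1-methylidene-3-R-cyclobutane
Product: 23 (1R,5R,7S)-4-methyl-6-methylidene-7-R-bicyclo[3.1.1]hept-3-en-2-one (R anti to the enone bridge)
Conditions: K2CO3, 18-crown-6, toluene, 50 °C
Reagents that add atoms: none
Why: Intramolecular Horner–Wadsworth–Emmons olefination: the base removes only the most acidic proton (between P=O and C=O), the phosphonate carbanion adds to the C9 acetyl group across the cis-1,3 positions of the cyclobutane, and loss of diethyl phosphate makes the closure to the strained enone irreversible; C5, C9 and C10 are untouched, the enone regiochemistry follows from which arm carries phosphorus, and the minor diastereomer left from step 6 would be removed here.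

Step 14
Reactants: 23 (1R,5R,7S)-4-methyl-6-methylidene-7-R-bicyclo[3.1.1]hept-3-en-2-one
Product: 24 (1R,5R,7S)-7-[(3R)-3-(TBSO)-5-hydroxy-2-methylpentan-2-yl]-4-methyl-6-methylidenebicyclo[3.1.1]hept-3-en-2-one
Conditions: DDQ, CH2Cl2/pH 7 buffer, 0 °C
Reagents that add atoms: none
Why: Oxidative cleavage of the PMB ether by DDQ leaves the TBS ether, the enone and the 1,1-disubstituted alkene alone.

Step 15
Reactants: 24 (1R,5R,7S)-7-[(3R)-3-(TBSO)-5-hydroxy-2-methylpentan-2-yl]-4-methyl-6-methylidenebicyclo[3.1.1]hept-3-en-2-one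
Product: 25 (1R,5R,7S)-7-[(3R)-3-(TBSO)-2-methyl-5-oxopentan-2-yl]-4-methyl-6-methylidenebicyclo[3.1.1]hept-3-en-2-one (methylene enone aldehyde)
Conditions: Dess–Martin periodinane, NaHCO3, CH2Cl2, rt
Reagents that add atoms: none
Why: Dess–Martin oxidation gives the β-silyloxy aldehyde without base, so neither elimination of the silyloxy group nor epimerisation at C1 is expected.

Step 16
Reactants: 25 methylene enone aldehyde
Product: 27 tricyclic C3 alcohol with C1 OTBS (1R,3R,4R,5R,9R,10S by the overview labels), via phenylsilyl ether 26 (not isolated)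
Conditions: Co(salen)Cl [salen = N,N′-bis(3,5-di-tert-butylsalicylidene)ethane-1,2-diaminate] (10 mol %), CrCl2 (30 mol %), PhSiH3 (2 equiv), THF (0.01 M), rt; then aq. K2CO3
Reagents that add atoms: none
Why: Proposed new method: a trivalent cobalt hydride formed from Co(salen)Cl and PhSiH3 passes a hydrogen atom to the CH2 terminus of the exocyclic alkene, which makes the C4 methyl group and a tertiary cyclobutyl radical that divalent chromium should trap faster than it can fragment; the trivalent alkylchromium then adds to the tethered C3 aldehyde and the chromium alkoxide is silylated by the silane, which also returns hydride to the metals (first product 26, hydrolysed to 27 on work-up). The closest known reaction is the intermolecular cobalt-hydride/chromium branch-selective coupling of 1,1-disubstituted alkenes with aldehydes, which gives a quaternary carbon next to a secondary alcohol; its use to close a ring is new. The C3–C4 bond closes the seven-membered ring C4–C3–C2–C1–C11–C10–C5 by attack of C4 on the carbonyl carbon (7-exo-trig at C=O). C4 is set by the tether: the chain on C10 lies anti to the enone bridge and reaches only the C4 face that points towards C10, so the new methyl group ends up syn to the enone bridge. C3 is set relative to the C1 silyl ether: in a twist-chair closure with the OTBS group pseudo-equatorial, the chromium-bound carbonyl oxygen should turn away from the C11 methyl groups, which places the C3 oxygen 1,3-anti to the C1 oxygen. The step needs the aldehyde to react in preference to the C6 enone and the 1,1-disubstituted alkene in preference to the enone alkene, which the aldehyde preference of organochromium reagents and the preference of the cobalt hydride for the electron-rich, less substituted alkene should secure.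

Step 17
Reactants: 27 tricyclic C3 alcohol with C1 OTBS
Product: 28 C3 isobutyrate of 27 (C1 OTBS)
Conditions: isobutyric anhydride, Et3N, DMAP, CH2Cl2, rt
Reagents that add atoms: isobutyric anhydride, CC(C)C(=O)OC(=O)C(C)C
Why: DMAP-catalysed acylation esterifies the only free hydroxyl group (C3) with retention of configuration.

Step 18
Reactants: 28 C3 isobutyrate with C1 OTBS
Product: 29 C1 alcohol with C3 isobutyrate
Conditions: HF·pyridine, pyridine, THF, 0 °C to rt
Reagents that add atoms: none
Why: Fluoride-mediated desilylation under weakly acidic conditions frees the C1 alcohol without the base that could move the isobutyryl group from O3 to O1.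

Step 19
Reactants: 29 C1 alcohol with C3 isobutyrate
Product: 30 target, C1 methacrylate and C3 isobutyrate (1R,3R,4R,5R,9R,10S by the overview labels)
Conditions: methacrylic anhydride, Et3N, DMAP, BHT (trace), CH2Cl2, rt
Reagents that add atoms: methacrylic anhydride, C=C(C)C(=O)OC(=O)C(C)=C
Why: DMAP-catalysed acylation of the C1 alcohol with the anhydride gives the methacrylate with retention at C1, and the radical inhibitor keeps the acrylate from polymerising.

**Compound list**
1 | 3-(PMBO)propan-1-ol | COc1ccc(COCCCO)cc1 | starting material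
2 | 3-(PMBO)propanal | COc1ccc(COCCC=O)cc1 | intermediate
3 | 3-methylbuta-1,2-diene | CC(C)=C=C | starting material
4 | B-(3-methylbut-2-en-1-yl)diisopinocampheylborane, Ipc from (+)-α-pinene (not isolated) | CC(C)=CCB([C@@H]1C[C@@H]2C[C@H]([C@H]1C)C2(C)C)[C@@H]1C[C@@H]2C[C@H]([C@H]1C)C2(C)C | intermediate
5 | diisopinocampheylborinic ester of 6 (not isolated) | C=CC(C)(C)[C@H](OB([C@@H]1C[C@@H]2C[C@H]([C@H]1C)C2(C)C)[C@@H]1C[C@@H]2C[C@H]([C@H]1C)C2(C)C)CCOCc1ccc(OC)cc1 | intermediate
6 | (3R)-1-(PMBO)-4,4-dimethylhex-5-en-3-ol | C=CC(C)(C)[C@H](O)CCOCc1ccc(OC)cc1 | intermediate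
7 | (3R)-3-(TBSO)-1-(PMBO)-4,4-dimethylhex-5-ene | C=CC(C)(C)[C@H](O[Si](C)(C)C(C)(C)C)CCOCc1ccc(OC)cc1 | intermediate
8 | trichloroacetyl chloride | O=C(Cl)C(Cl)(Cl)Cl | starting material
9 | dichloroketene (not isolated) | O=C=C(Cl)Cl | intermediate
10 | 2,2-dichloro-3-R-cyclobutan-1-one, both ring epimers | O=C1CC(C(C)(C)[C@H](O[Si](C)(C)C(C)(C)C)CCOCc2ccc(OC)cc2)C1(Cl)Cl | intermediate
11 | 3-R-cyclobutan-1-one | O=C1CC(C(C)(C)[C@H](O[Si](C)(C)C(C)(C)C)CCOCc2ccc(OC)cc2)C1 | intermediate
12 | (3S)-3-R-1-(triethylsilyloxy)cyclobut-1-ene, double bond C4=C5 | CC[Si](CC)(CC)OC1=C[C@@H](C(C)(C)[C@H](O[Si](C)(C)C(C)(C)C)CCOCc2ccc(OC)cc2)C1 | intermediate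
13 | diethyl (2-oxoethyl)phosphonate | CCOP(=O)(CC=O)OCC | starting material
14 | (2S,3S)-2-[2-(diethoxyphosphoryl)-1-hydroxyethyl]-3-R-cyclobutan-1-one, arm on C5 trans to R, both carbinol epimers | O=C1[C@H](C(O)CP(=O)(OCC)OCC)[C@@H](C(C)(C)[C@H](O[Si](C)(C)C(C)(C)C)CCOCc2ccc(OC)cc2)C1 | intermediate
15 | (2S,3S)-2-[2-(diethoxyphosphoryl)-1-(TESO)ethyl]-3-R-cyclobutan-1-one | O=C1[C@H](C(O[Si](CC)(CC)CC)CP(=O)(OCC)OCC)[C@@H](C(C)(C)[C@H](O[Si](C)(C)C(C)(C)C)CCOCc2ccc(OC)cc2)C1 | intermediate
16 | acetaldehyde | CC=O | starting material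
17 | (2S,3S,4R)-2-[2-(diethoxyphosphoryl)-1-(TESO)ethyl]-3-R-4-[1-(TESO)ethyl]cyclobutan-1-one, both arms trans to R | O=C1[C@H](C(O[Si](CC)(CC)CC)CP(=O)(OCC)OCC)[C@@H](C(C)(C)[C@H](O[Si](C)(C)C(C)(C)C)CCOCc2ccc(OC)cc2)[C@@H]1C(C)O[Si](CC)(CC)CC | intermediate
18 | methyltriphenylphosphonium bromide | [Br-].C[P+](c1ccccc1)(c1ccccc1)c1ccccc1 | starting material
19 | methylenetriphenylphosphorane (not isolated) | C=P(c1ccccc1)(c1ccccc1)c1ccccc1 | intermediate
20 | (2R,3S,4S)-2-[2-(diethoxyphosphoryl)-1-(TESO)ethyl]-1-methylidene-3-R-4-[1-(TESO)ethyl]cyclobutane | C=C1[C@H](C(O[Si](CC)(CC)CC)CP(=O)(OCC)OCC)[C@@H](C(C)(C)[C@H](O[Si](C)(C)C(C)(C)C)CCOCc2ccc(OC)cc2)[C@@H]1C(C)O[Si](CC)(CC)CC | intermediate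
21 | (2R,3S,4S)-2-[2-(diethoxyphosphoryl)-1-hydroxyethyl]-4-(1-hydroxyethyl)-1-methylidene-3-R-cyclobutane | C=C1[C@H](C(O)CP(=O)(OCC)OCC)[C@@H](C(C)(C)[C@H](O[Si](C)(C)C(C)(C)C)CCOCc2ccc(OC)cc2)[C@@H]1C(C)O | intermediate
22 | (2R,3S,4S)-4-acetyl-2-[(diethoxyphosphoryl)acetyl]-1-methylidene-3-R-cyclobutane | C=C1[C@H](C(=O)CP(=O)(OCC)OCC)[C@@H](C(C)(C)[C@H](O[Si](C)(C)C(C)(C)C)CCOCc2ccc(OC)cc2)[C@@H]1C(C)=O | intermediate
23 | (1R,5R,7S)-4-methyl-6-methylidene-7-R-bicyclo[3.1.1]hept-3-en-2-one, R anti to the enone bridge | C=C2[C@@H]3C(=O)C=C(C)[C@H]2[C@@H]3C(C)(C)[C@H](O[Si](C)(C)C(C)(C)C)CCOCc1ccc(OC)cc1 | intermediate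
24 | (1R,5R,7S)-7-[(3R)-3-(TBSO)-5-hydroxy-2-methylpentan-2-yl]-4-methyl-6-methylidenebicyclo[3.1.1]hept-3-en-2-one | C=C2[C@@H]3C(=O)C=C(C)[C@H]2[C@@H]3C(C)(C)[C@H](O[Si](C)(C)C(C)(C)C)CCO | intermediate
25 | (1R,5R,7S)-7-[(3R)-3-(TBSO)-2-methyl-5-oxopentan-2-yl]-4-methyl-6-methylidenebicyclo[3.1.1]hept-3-en-2-one, the methylene enone aldehyde | C=C2[C@@H]3C(=O)C=C(C)[C@H]2[C@@H]3C(C)(C)[C@H](O[Si](C)(C)C(C)(C)C)CC=O | intermediate
26 | O3-phenylsilyl ether of 27 (not isolated) | CC(C)(C)[Si](C)(C)O[C@@H]1C[C@@H](O[SiH2]c2ccccc2)[C@@]2(C)[C@@H]3C(=O)C=C(C)[C@H]2[C@@H]3C1(C)C | intermediate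
27 | tricyclic alcohol, C1 OTBS, C3 OH 1,3-anti, C4 methyl syn to the enone bridge | CC(C)(C)[Si](C)(C)O[C@@H]1C[C@@H](O)[C@@]2(C)[C@@H]3C(=O)C=C(C)[C@H]2[C@@H]3C1(C)C | intermediate
28 | C3 isobutyrate, C1 OTBS | CC(C)(C)[Si](C)(C)O[C@@H]1C[C@@H](OC(=O)C(C)C)[C@@]2(C)[C@@H]3C(=O)C=C(C)[C@H]2[C@@H]3C1(C)C | intermediate
29 | C3 isobutyrate, C1 OH | O[C@@H]1C[C@@H](OC(=O)C(C)C)[C@@]2(C)[C@@H]3C(=O)C=C(C)[C@H]2[C@@H]3C1(C)C | intermediate
30 | CNP0214356.1, C1 methacrylate, C3 isobutyrate | C=C(C)C(=O)O[C@@H]1C[C@@H](OC(=O)C(C)C)[C@@]2(C)[C@@H]3C(=O)C=C(C)[C@H]2[C@@H]3C1(C)C | target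

**Count and risks**
Total steps: 19. Longest linear sequence: 19 steps (from 1); compounds 3, 8, 13, 16 and 18 enter as commercial building blocks.

Step 16 (most likely to fail). The tertiary C4 radical may fragment (β-scission of a cyclobutane bond or a 1,2-acyl shift) or be reduced before divalent chromium captures it; the metals may fail to turn over; or the carbonyl face may be chosen badly, giving the C3 epimer. The fallback keeps the precursor but uses a different bond-forming event that is known for five- and six-membered rings, not yet for a seven-membered one, so it carries the same ring-size uncertainty: the iron-hydride radical cyclisation of alkene-tethered aldehydes and ketones. With Fe(acac)3 and PhSiH3 in EtOH at 50 °C the same tertiary radical would add directly to the carbonyl carbon and the alkoxy radical would be reduced in place, with no organochromium intermediate. It sets out from 25 and comes back at 27, and makes no new compound.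

Step 6. The amide may discriminate poorly between the two α-CH2 groups, or select the other one. The fallback gives up reagent control and relies on the C1 stereocentre for a separation. Compound 11 with LiN(iPr)2 and TESCl would give 12 together with the regioisomeric enol ether F1 (double bond towards C9). Mukaiyama aldol addition of the mixture to 13 would give 14 together with the C9-arm aldol F2. These two are diastereomers and would be separated by chromatography (preparative HPLC if needed), and F2 discarded. It sets out from 11 and comes back at 14.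

Step 4. The PMB or TBS ether may be lost to ZnCl2 and the acid chloride, or the hindered vinyl group may react so slowly that the ketene polymerises. The fallback is a keteniminium [2+2] cycloaddition: N,N-dimethylacetamide, Tf2O and 2,6-di-tert-butylpyridine with 7 in 1,2-dichloroethane would give the cyclobutaniminium triflate F3, and hydrolysis with aq. NaHCO3 would give 11 directly, so the dechlorination is not needed. It sets out from 7 and comes back at 11.

**Further compounds**
F0 | step 16 | none | none
F1 | step 6 | (3R)-3-R-1-(triethylsilyloxy)cyclobut-1-ene, double bond C4=C9 | CC[Si](CC)(CC)OC1=C[C@H](C(C)(C)[C@H](O[Si](C)(C)C(C)(C)C)CCOCc2ccc(OC)cc2)C1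
F2 | step 6 | (2R,3R)-2-[2-(diethoxyphosphoryl)-1-hydroxyethyl]-3-R-cyclobutan-1-one, arm on C9 | O=C1C[C@@H](C(C)(C)[C@H](O[Si](C)(C)C(C)(C)C)CCOCc2ccc(OC)cc2)[C@@H]1C(O)CP(=O)(OCC)OCC
F3 | step 4 | N,N-dimethyl-3-R-cyclobutan-1-iminium trifluoromethanesulfonate | C[N+](C)=C1CC(C(C)(C)[C@H](O[Si](C)(C)C(C)(C)C)CCOCc2ccc(OC)cc2)C1.[O-]S(=O)(=O)C(F)(F)F
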